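**Plan**

- Retrosynthesis cuts, in this order: the C8 ester; the ring bond C1–C2 of the enone; in one operation the lactone bond O–C6 and the C13–OAc bond; then C7–C11, C7–C8 and C5–C6. Atom numbers are germacrane numbers (C12 lactone carbonyl, C13 the CH2OAc carbon, C14 on C10, C15 on C4); TBS = tert-butyldimethylsilyl.
- Enabling feature: in the butenolide ring (O, C12, C11, C7, C6) the C7=C11 bond carries the lactone oxygen on C6 and the acetate on C13 in a 1,4 relation. Both oxygens can therefore be delivered to the termini of a diene C13=C11–C7=C6 whose C11 already bears the carboxyl carbon C12.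
- Forward: two C5 units from but-3-yn-1-ol (syn-carboalumination; iodide 4 and bromide 9) are joined through an ethynyl C2 unit (C6, C7) to ynone 13. Hydrostannation, CBS reduction and Stille coupling with methyl 2-bromoacrylate lead to dienoic acid 19.
- Rings: the butenolide forms first (step 13); the ten-membered carbocycle forms second by Nozaki–Hiyama–Kishi closure of C1–C2 (step 16). Oxidation to the C2 ketone, desilylation and methacrylation finish the route.
- Stereochemistry: C8 by reagent control (CBS reduction); C6 from C8 in step 13 (A(1,3) strain); both E ring alkenes from carboalumination; C6=C7 from syn-hydrostannation; C7=C11 fixed by the lactone ring.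

Key step: step 13

Step 1
Reactants: 1 but-3-yn-1-ol
Product: 2 TBS ether of but-3-yn-1-ol
Conditions: TBSCl, imidazole, CH2Cl2, 0 °C to rt
Reagents that add atoms: tert-butyldimethylsilyl chloride CC(C)(C)[Si](C)(C)Cl
Why: Standard silylation of the primary alcohol (the later C2 oxygen); the silyl ether is carried through the carboalumination and the acetylide chemistry.

Step 2
Reactants: 2 TBS ether of but-3-yn-1-ol
Product: 4 (E)-alkenyl iodide silyl ether, via silyloxy alkenylalane 3 (not isolated)
Conditions: Me3Al (2.5 equiv), Cp2ZrCl2 (25 mol%), CH2Cl2, 0 °C to rt; then I2, THF, −30 to 0 °C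
Reagents that add atoms: trimethylaluminium C[Al](C)C; iodine II
Why: Negishi zirconium-catalysed syn-carboalumination of the terminal alkyne puts the methyl group (C15) on the internal and aluminium on the terminal carbon, and iodinolysis with retention should give the E iodide that becomes C4=C5.

Step 3
Reactants: 4 (E)-alkenyl iodide silyl ether; 5 ethynylmagnesium bromide
Product: 7 (E)-enyne silyl ether, via ethynylzinc bromide 6 (not isolated)
Conditions: 5, ZnBr2, THF, 0 °C; then 4, Pd(PPh3)4 (5 mol%), THF, rt
Reagents that add atoms: none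
Why: Negishi alkynylation of the alkenyl iodide with retention of the E geometry introduces C6 and C7 as a terminal alkyne.

Step 4
Reactants: 1 but-3-yn-1-ol
Product: 9 (E)-4-bromo-3-methylbut-3-en-1-ol, via alkoxide alkenylalane 8 (not isolated)
Conditions: Me3Al (3 equiv), Cp2ZrCl2 (25 mol%), CH2Cl2, 0 °C to rt; then N-bromosuccinimide, THF, −78 to 0 °C; H2O work-up
Reagents that add atoms: trimethylaluminium C[Al](C)C; N-bromosuccinimide O=C1CCC(=O)N1Br
Why: Syn-carboalumination of the free alcohol, carried as its dimethylaluminium alkoxide, followed by bromination with retention; the bromide is chosen because it should survive the zerovalent-palladium steps 8 and 11 and still serve in the Nozaki–Hiyama–Kishi closure.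

Step 5
Reactants: 9 (E)-4-bromo-3-methylbut-3-en-1-ol
Product: 10 (E)-4-bromo-3-methylbut-3-enal
Conditions: Dess–Martin periodinane, NaHCO3, CH2Cl2, 0 °C; used at once
Reagents that add atoms: none
Why: Dess–Martin oxidation under buffered, non-basic conditions should give the β,γ-unsaturated aldehyde without migration of the double bond into conjugation.

Step 6
Reactants: 7 (E)-enyne silyl ether; 10 (E)-4-bromo-3-methylbut-3-enal
Product: 12 racemic propargylic alcohol, via lithium acetylide 11 (not isolated)
Conditions: 7, n-BuLi, THF, −78 °C; then 10, −78 °C; aq. NH4Cl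
Reagents that add atoms: none
Why: 1,2-Addition of a lithium acetylide to the aldehyde at low temperature forms C7–C8; the uncontrolled C8 centre is erased in step 7.

Step 7
Reactants: 12 racemic propargylic alcohol
Product: 13 ynone
Conditions: activated MnO2 (excess), CH2Cl2, rt
Reagents that add atoms: none
Why: MnO2 oxidises the propargylic alcohol selectively and prepares both the regiocontrolled hydrostannation and the enantioselective reduction.

Step 8
Reactants: 13 ynone
Product: 14 α-stannyl dienone
Conditions: Bu3SnH (1.05 equiv, slow addition), PdCl2(PPh3)2 (2 mol%), THF, 0 °C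
Reagents that add atoms: tributyltin hydride CCCC[SnH](CCCC)CCCC
Why: Palladium-catalysed syn-hydrostannation of an alkynyl ketone delivers hydride to the β-carbon C6 and tin to the α-carbon C7, so C5 and C8 end up cis on C6=C7; the unactivated alkenyl bromide should not react with zerovalent palladium at 0 °C.

Step 9
Reactants: 14 α-stannyl dienone
Product: 15 (S)-dienol stannane
Conditions: (R)-2-methyl-CBS-oxazaborolidine (0.5 equiv), catecholborane (2 equiv), toluene, −78 °C; then H2O
Reagents that add atoms: none
Why: CBS reduction; the α-stannylated dienyl group is the large ketone substituent, so the (R)-oxazaborolidine should give the (S)-carbinol at C8 by 1,2-hydride delivery under reagent control.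

Step 10
Reactants: 15 (S)-dienol stannane
Product: 16 bis-silyl ether stannane
Conditions: TBSCl, imidazole, DMF, rt
Reagents that add atoms: tert-butyldimethylsilyl chloride CC(C)(C)[Si](C)(C)Cl
Why: Standard silylation; the ether prevents lactonization of O8 onto C12 after step 11 and supplies the small oxygen flank used for face selection in step 13.

Step 11
Reactants: 16 bis-silyl ether stannane; 17 methyl 2-bromoacrylate
Product: 18 triene methyl ester
Conditions: Pd(PPh3)4 (10 mol%), CuI (20 mol%), CsF (2 equiv), DMF, rt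
Reagents that add atoms: none
Why: Stille coupling with copper iodide and fluoride promotion for the hindered α-branched alkenylstannane, with retention of the C6=C7 geometry; oxidative addition should occur at the activated C–Br bond of the bromoacrylate in preference to the unactivated alkenyl bromide at C1.

Step 12
Reactants: 18 triene methyl ester
Product: 19 dienoic acid
Conditions: LiOH, THF/H2O, 0 °C to rt; then aq. HCl to pH 4 at 0 °C; used without storage
Reagents that add atoms: lithium hydroxide [Li+].[OH-]
Why: Saponification of the methyl ester; silyl ethers, alkenyl bromide and diene should be stable to LiOH at 0 °C, and immediate use limits Diels–Alder dimerization of the 2-carboxy diene.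

Step 13
Reactants: 19 dienoic acid
Product: 21 (5R)-butenolide, via allylpalladium acetate 20 (not isolated)
Conditions: Pd(OAc)2 (10 mol%), p-benzoquinone (2 equiv), LiOAc (2 equiv), acetone/AcOH 4:1, rt
Reagents that add atoms: acetic acid CC(=O)O
Why: Proposed new method: Pd(OAc)2 binds the C6=C7 bond of the 1,3-diene-2-carboxylic acid, the C12 carboxylate adds to C6 anti to palladium, the C7–Pd σ-complex becomes the η3-allyl complex over C7–C11–C13 (20), acetate attacks its unhindered C13 terminus, and p-benzoquinone returns zerovalent palladium to the divalent state. The closest known reaction types are the palladium/benzoquinone 1,4-acyloxylactonization of conjugated dienes that carry the acid in a side chain and the divalent-palladium oxidative cyclization of 3-alkenoic acids to butenolides; new here is a diene bearing the carboxyl group on its own C2 (C11), which places lactone oxygen and acetate 1,4 across the new C7=C11 bond. The butenolide ring closes in the 5-endo-trig mode, accessible because the acrylic acid unit can rotate about C7–C11 to bring the carboxylate over C6. C6 is controlled by C8: with C5 cis to C8 on C6=C7, A(1,3) strain keeps H8 in the alkene plane, palladium should take the face flanked by the small, weakly coordinating silyloxy oxygen, and the carboxylate then enters from the face flanked by the C9 methylene, which corresponds to 6R. The step needs carboxylate attack at C6 (not C13 or C4) and acetate attack at C13 (not C7): the five-membered ring size, the fully substituted C7 and C4 termini and the inertness of alkenyl bromide and silyl ethers toward divalent palladium should secure this, and the ring fixes the geometry of the tetrasubstituted C7=C11 bond.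

Step 14
Reactants: 21 (5R)-butenolide
Product: 22 primary alcohol
Conditions: HF·pyridine, pyridine, THF, 0 °C
Reagents that add atoms: none
Why: Buffered HF·pyridine should cleave the unhindered primary silyl ether at C2 much faster than the secondary one at C8, which is flanked by the fully substituted C7.

Step 15
Reactants: 22 primary alcohol
Product: 23 aldehyde
Conditions: Dess–Martin periodinane, NaHCO3, CH2Cl2, 0 °C; used at once
Reagents that add atoms: none
Why: Dess–Martin oxidation gives the β,γ-unsaturated C2 aldehyde under neutral conditions that should not move the C4=C5 bond or epimerise C6.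

Step 16
Reactants: 23 aldehyde
Product: 25 macrocyclic allylic alcohol (C2 epimers), via alkenylchromium dichloride 24 (not isolated)
Conditions: CrCl2 (10 equiv), NiCl2 (5 mol%), DMSO/THF, 0.002 M, rt to 45 °C; aqueous work-up
Reagents that add atoms: none
Why: Nozaki–Hiyama–Kishi reaction: nickel-catalysed activation of the alkenyl bromide, transfer to trivalent chromium and chemoselective 1,2-addition to the aldehyde should close the ten-membered ring at C1–C2 with retention of the E geometry at C1=C10; the C2 epimers converge in step 17.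

Step 17
Reactants: 25 macrocyclic allylic alcohol
Product: 26 macrocyclic enone silyl ether
Conditions: Dess–Martin periodinane, NaHCO3, CH2Cl2, 0 °C
Reagents that add atoms: none
Why: Dess–Martin oxidation of the allylic alcohol gives the C1(10)-en-2-one; neutral conditions should leave the C4=C5 bond β,γ to the ketone and the C6 centre untouched.

Step 18
Reactants: 26 macrocyclic enone silyl ether
Product: 27 C8 alcohol
Conditions: HF·pyridine, THF, 0 °C to rt
Reagents that add atoms: none
Why: Fluoride cleavage of the secondary silyl ether under mildly acidic conditions that should not enolise the butenolide or the ketone.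

Step 19
Reactants: 27 C8 alcohol; 28 methacrylic anhydride
Product: 29 target compound
Conditions: DMAP (20 mol%), i-Pr2NEt, CH2Cl2, 0 °C
Reagents that add atoms: none
Why: DMAP-catalysed acylation of the secondary allylic alcohol with retention at C8; attack of O8 on the lactone carbonyl would need a bridgehead alkene in the tetrahedral intermediate, so acyl migration is not expected.

**Compound list**

1 | but-3-yn-1-ol | C#CCCO | starting material
2 | tert-butyl(but-3-yn-1-yloxy)dimethylsilane | C#CCCO[Si](C)(C)C(C)(C)C | intermediate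
3 | (E)-tert-butyl{[4-(dimethylalumanyl)-3-methylbut-3-en-1-yl]oxy}dimethylsilane (silyloxy alkenylalane, not isolated) | CC(C)(C)[Si](C)(C)OCC/C(C)=C/[Al](C)C | intermediate
4 | (E)-tert-butyl[(4-iodo-3-methylbut-3-en-1-yl)oxy]dimethylsilane | CC(C)(C)[Si](C)(C)OCC/C(C)=C/I | intermediate
5 | ethynylmagnesium bromide | C#C[Mg]Br | starting material
6 | ethynylzinc bromide (not isolated) | C#C[Zn]Br | intermediate
7 | (E)-tert-butyldimethyl[(3-methylhex-3-en-5-yn-1-yl)oxy]silane | CC(C)(C)[Si](C)(C)OCC/C(C)=C/C#C | intermediate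
8 | dimethylaluminium (E)-4-(dimethylalumanyl)-3-methylbut-3-en-1-olate (alkoxide alkenylalane, not isolated) | C[Al](C)OCC/C(C)=C/[Al](C)C | intermediate
9 | (E)-4-bromo-3-methylbut-3-en-1-ol | OCC/C(C)=C/Br | intermediate
10 | (E)-4-bromo-3-methylbut-3-enal | O=CC/C(C)=C/Br | intermediate
11 | lithium acetylide of 7 (not isolated) | CC(C)(C)[Si](C)(C)OCC/C(C)=C/C#C[Li] | intermediate
12 | rac-(1E,7E)-1-bromo-10-[(tert-butyldimethylsilyl)oxy]-2,8-dimethyldeca-1,7-dien-5-yn-4-ol | CC(C)(C)[Si](C)(C)OCC/C(C)=C/C#CC(O)C/C(C)=C/Br | intermediate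
13 | (1E,7E)-1-bromo-10-[(tert-butyldimethylsilyl)oxy]-2,8-dimethyldeca-1,7-dien-5-yn-4-one | CC(C)(C)[Si](C)(C)OCC/C(C)=C/C#CC(=O)C/C(C)=C/Br | intermediate
14 | (1E,5E,7E)-1-bromo-10-[(tert-butyldimethylsilyl)oxy]-2,8-dimethyl-5-(tributylstannyl)deca-1,5,7-trien-4-one | O=C(C/C(C)=C/Br)/C([Sn](CCCC)(CCCC)CCCC)=C\C=C(/C)CCO[Si](C)(C)C(C)(C)C | intermediate
15 | (4S,1E,5E,7E)-1-bromo-10-[(tert-butyldimethylsilyl)oxy]-2,8-dimethyl-5-(tributylstannyl)deca-1,5,7-trien-4-ol | O[C@@H](C/C(C)=C/Br)/C([Sn](CCCC)(CCCC)CCCC)=C\C=C(/C)CCO[Si](C)(C)C(C)(C)C | intermediate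
16 | (4S,1E,5E,7E)-1-bromo-4,10-bis[(tert-butyldimethylsilyl)oxy]-2,8-dimethyl-5-(tributylstannyl)deca-1,5,7-triene | CC(C)(C)[Si](C)(C)O[C@@H](C/C(C)=C/Br)/C([Sn](CCCC)(CCCC)CCCC)=C\C=C(/C)CCO[Si](C)(C)C(C)(C)C | intermediate
17 | methyl 2-bromoprop-2-enoate (methyl 2-bromoacrylate) | C=C(Br)C(=O)OC | starting material
18 | methyl (3Z,5E)-3-[(1S,3E)-4-bromo-1-[(tert-butyldimethylsilyl)oxy]-3-methylbut-3-en-1-yl]-8-[(tert-butyldimethylsilyl)oxy]-6-methyl-2-methylideneocta-3,5-dienoate | CC(C)(C)[Si](C)(C)O[C@@H](C/C(C)=C/Br)/C(C(=C)C(=O)OC)=C\C=C(/C)CCO[Si](C)(C)C(C)(C)C | intermediate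
19 | (3Z,5E)-3-[(1S,3E)-4-bromo-1-[(tert-butyldimethylsilyl)oxy]-3-methylbut-3-en-1-yl]-8-[(tert-butyldimethylsilyl)oxy]-6-methyl-2-methylideneocta-3,5-dienoic acid | CC(C)(C)[Si](C)(C)O[C@@H](C/C(C)=C/Br)/C(C(=C)C(=O)O)=C\C=C(/C)CCO[Si](C)(C)C(C)(C)C | intermediate
20 | allylpalladium acetate of the closed lactone, drawn as its C13-bound η1 form (not isolated) | CC(C)(C)[Si](C)(C)O[C@@H](C/C(C)=C/Br)C1=C(C[Pd]OC(C)=O)C(=O)O[C@@H]1/C=C(\C)CCO[Si](C)(C)C(C)(C)C | intermediate
21 | (5R)-3-(acetoxymethyl)-4-[(1S,3E)-4-bromo-1-[(tert-butyldimethylsilyl)oxy]-3-methylbut-3-en-1-yl]-5-[(1E)-4-[(tert-butyldimethylsilyl)oxy]-2-methylbut-1-en-1-yl]furan-2(5H)-one | CC(C)(C)[Si](C)(C)O[C@@H](C/C(C)=C/Br)C1=C(COC(C)=O)C(=O)O[C@@H]1/C=C(\C)CCO[Si](C)(C)C(C)(C)C | intermediate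
22 | (5R)-3-(acetoxymethyl)-4-[(1S,3E)-4-bromo-1-[(tert-butyldimethylsilyl)oxy]-3-methylbut-3-en-1-yl]-5-[(1E)-4-hydroxy-2-methylbut-1-en-1-yl]furan-2(5H)-one | CC(C)(C)[Si](C)(C)O[C@@H](C/C(C)=C/Br)C1=C(COC(C)=O)C(=O)O[C@@H]1/C=C(\C)CCO | intermediate
23 | (5R)-3-(acetoxymethyl)-4-[(1S,3E)-4-bromo-1-[(tert-butyldimethylsilyl)oxy]-3-methylbut-3-en-1-yl]-5-[(1E)-2-methyl-4-oxobut-1-en-1-yl]furan-2(5H)-one | CC(C)(C)[Si](C)(C)O[C@@H](C/C(C)=C/Br)C1=C(COC(C)=O)C(=O)O[C@@H]1/C=C(\C)CC=O | intermediate
24 | alkenylchromium dichloride derived from 23 (not isolated) | CC(C)(C)[Si](C)(C)O[C@@H](C/C(C)=C/[Cr](Cl)Cl)C1=C(COC(C)=O)C(=O)O[C@@H]1/C=C(\C)CC=O | intermediate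
25 | (6R,8S)-13-acetoxy-8-[(tert-butyldimethylsilyl)oxy]-2-hydroxygermacra-1(10)E,4E,7(11)-trien-12,6-olide (both C2 epimers) | CC(C)(C)[Si](C)(C)O[C@H]1C/C(C)=C/C(O)C/C(C)=C/[C@H]2OC(=O)C(COC(C)=O)=C12 | intermediate
26 | (6R,8S)-13-acetoxy-8-[(tert-butyldimethylsilyl)oxy]-2-oxogermacra-1(10)E,4E,7(11)-trien-12,6-olide | CC(C)(C)[Si](C)(C)O[C@H]1C/C(C)=C/C(=O)C/C(C)=C/[C@H]2OC(=O)C(COC(C)=O)=C12 | intermediate
27 | (6R,8S)-13-acetoxy-8-hydroxy-2-oxogermacra-1(10)E,4E,7(11)-trien-12,6-olide | O[C@H]1C/C(C)=C/C(=O)C/C(C)=C/[C@H]2OC(=O)C(COC(C)=O)=C12 | intermediate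
28 | methacrylic anhydride | C=C(C)C(=O)OC(=O)C(C)=C | starting material
29 | (6R,8S)-13-acetoxy-8-(methacryloyloxy)-2-oxogermacra-1(10)E,4E,7(11)-trien-12,6-olide (CNP0325594.1) | C=C(C)C(=O)O[C@H]1C/C(C)=C/C(=O)C/C(C)=C/[C@H]2OC(=O)C(COC(C)=O)=C12 | target

**Step count and risks**

Total step count: 19. Longest linear sequence: 17 steps (steps 1, 2, 3 and 6 to 19).

Steps most likely to fail:

1. Step 13. Palladium may bind the other face of C6=C7, or the oxygen may be delivered syn instead of anti, so that C6 forms with low or reversed selectivity. The conjugated triene acid may also dimerize, or be acetoxylated across C4–C7 before the carboxylate closes. The fallback sets out from acid 19 and uses known chemistry. PhSeCl (CH2Cl2, −78 °C) should effect the 5-endo phenylselenolactonization of the 3-alkenoic acid, the reversibly formed seleniranium ion on C6=C7 being opened by the carboxylate at C6, to give the α-methylene β-phenylselanyl lactone F1. Oxidation (H2O2, pyridine, 0 °C) gives the allylic selenoxide, which should undergo [2,3]-sigmatropic rearrangement to the C13 selenenate and hydrolysis to the 13-hydroxybutenolide F2. Acetylation (Ac2O, pyridine, DMAP) comes back to the route at 21.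

2. Step 16. Activation of the trisubstituted alkenyl bromide may be slow, so that oligomerization and reduction compete at the required dilution, and low-valent nickel may ionise the activated allylic acetate. The fallback sets out from triene ester 18 and closes the carbocycle before the lactone, on a substrate that has no allylic acetate. HF·pyridine gives the primary alcohol F3 and Dess–Martin oxidation the aldehyde F4. The CrCl2/NiCl2 closure, now helped by the rigid C4–C7 diene (the ring type of germacrene C), gives the macrocyclic alcohol F5. LiOH gives the hydroxy acid F6 and Dess–Martin oxidation the keto acid F7. The acetoxylactonization of step 13 applied to F7 comes back to the route at 26.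

3. Step 11. Transmetalation from the hindered α-branched stannane may be slower than protodestannylation or cine substitution, and some oxidative addition at the C1 bromide would lead to oligomers. The fallback sets out from stannane 16 and reverses the polarity of the coupling. Iododestannylation (I2, CH2Cl2, 0 °C) gives the alkenyl iodide F8, whose C–I bond should react with zerovalent palladium far faster than either C–Br bond. Stille coupling with the known reagent ethyl 2-(tributylstannyl)acrylate (Pd(PPh3)4, CuI, CsF, DMF) gives the ethyl ester F9, and LiOH hydrolysis comes back to the route at 19.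

**Further compounds**

F1 | step 13 | (4S,5R)-4-[(1S,3E)-4-bromo-1-[(tert-butyldimethylsilyl)oxy]-3-methylbut-3-en-1-yl]-5-[(1E)-4-[(tert-butyldimethylsilyl)oxy]-2-methylbut-1-en-1-yl]-3-methylidene-4-(phenylselanyl)dihydrofuran-2(3H)-one, selenium on C7 anti to the oxygen on C6 | CC(C)(C)[Si](C)(C)O[C@@H](C/C(C)=C/Br)[C@]1([Se]c2ccccc2)C(=C)C(=O)O[C@@H]1/C=C(\C)CCO[Si](C)(C)C(C)(C)C
F2 | step 13 | (5R)-4-[(1S,3E)-4-bromo-1-[(tert-butyldimethylsilyl)oxy]-3-methylbut-3-en-1-yl]-5-[(1E)-4-[(tert-butyldimethylsilyl)oxy]-2-methylbut-1-en-1-yl]-3-(hydroxymethyl)furan-2(5H)-one | CC(C)(C)[Si](C)(C)O[C@@H](C/C(C)=C/Br)C1=C(CO)C(=O)O[C@@H]1/C=C(\C)CCO[Si](C)(C)C(C)(C)C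
F3 | step 16 | methyl (3Z,5E)-3-[(1S,3E)-4-bromo-1-[(tert-butyldimethylsilyl)oxy]-3-methylbut-3-en-1-yl]-8-hydroxy-6-methyl-2-methylideneocta-3,5-dienoate | CC(C)(C)[Si](C)(C)O[C@@H](C/C(C)=C/Br)/C(C(=C)C(=O)OC)=C\C=C(/C)CCO
F4 | step 16 | methyl (3Z,5E)-3-[(1S,3E)-4-bromo-1-[(tert-butyldimethylsilyl)oxy]-3-methylbut-3-en-1-yl]-6-methyl-2-methylidene-8-oxoocta-3,5-dienoate | CC(C)(C)[Si](C)(C)O[C@@H](C/C(C)=C/Br)/C(C(=C)C(=O)OC)=C\C=C(/C)CC=O
F5 | step 16 | methyl (8S)-8-[(tert-butyldimethylsilyl)oxy]-2-hydroxygermacra-1(10)E,4E,6Z,11(13)-tetraen-12-oate (both C2 epimers) | CC(C)(C)[Si](C)(C)O[C@H]1C/C(C)=C/C(O)C/C(C)=C/C=C1/C(=C)C(=O)OC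
F6 | step 16 | (8S)-8-[(tert-butyldimethylsilyl)oxy]-2-hydroxygermacra-1(10)E,4E,6Z,11(13)-tetraen-12-oic acid (both C2 epimers) | CC(C)(C)[Si](C)(C)O[C@H]1C/C(C)=C/C(O)C/C(C)=C/C=C1/C(=C)C(=O)O
F7 | step 16 | (8S)-8-[(tert-butyldimethylsilyl)oxy]-2-oxogermacra-1(10)E,4E,6Z,11(13)-tetraen-12-oic acid | CC(C)(C)[Si](C)(C)O[C@H]1C/C(C)=C/C(=O)C/C(C)=C/C=C1/C(=C)C(=O)O
F8 | step 11 | (4S,1E,5E,7E)-1-bromo-4,10-bis[(tert-butyldimethylsilyl)oxy]-5-iodo-2,8-dimethyldeca-1,5,7-triene | CC(C)(C)[Si](C)(C)O[C@@H](C/C(C)=C/Br)/C(I)=C\C=C(/C)CCO[Si](C)(C)C(C)(C)C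
F9 | step 11 | ethyl (3Z,5E)-3-[(1S,3E)-4-bromo-1-[(tert-butyldimethylsilyl)oxy]-3-methylbut-3-en-1-yl]-8-[(tert-butyldimethylsilyl)oxy]-6-methyl-2-methylideneocta-3,5-dienoate | CC(C)(C)[Si](C)(C)O[C@@H](C/C(C)=C/Br)/C(C(=C)C(=O)OCC)=C\C=C(/C)CCO[Si](C)(C)C(C)(C)C
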